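**Plan**

- Retrosynthesis: first the four O–benzyl bonds on the phenols are cut, then the two C–O bonds that relate each methyl group to a carboxyl-level carbon, then the central C2–C3 bond of the 2,3-dimethylbutane chain, and last the two-carbon extension back to an aryl aldehyde.
- Enabling feature: a C2 axis passes through the midpoint of the C2–C3 bond. C2 and C3 each carry H, CH3 and a 3,4-dihydroxy-5-methoxybenzyl group with the same (R) configuration, and each CH3 is a reduced acyl carbon. Each half is therefore the enolisable α-carbon of a 3-arylpropanoyl imide, and the target is the reduced homodimer of one fragment.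
- Forward: 5-hydroxyvanillin → dibenzyl ether → 3-arylpropanoic acid → chiral N-acyl oxazolidinone → oxidative enolate homodimerisation, which joins the chain at its midpoint (no ring is formed; both arenes are bought intact).
- Then two-directional end-group work on the C2-symmetric dimer: both imides → CH2OH → CH2OMs → CH3 at the same time, followed by hydrogenolysis of the four benzyl ethers.
- Stereochemistry: both stereocentres arise together in the dimerisation, each controlled by the (S)-4-isopropyloxazolidinone (L-valine series) on its own half; after the reduction of step 5 they are no longer epimerisable.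

Key step: step 4

Remark: compounds 1, 3 and 7 are taken as purchased, and LDA and LiEt3BH as commercial solutions. "Aryl" (Ar) below means 3,4-bis(benzyloxy)-5-methoxyphenyl.

**Route**

Step 1
Reactants: 1 5-hydroxyvanillin (3,4-dihydroxy-5-methoxybenzaldehyde)
Product: 2 3,4-bis(benzyloxy)-5-methoxybenzaldehyde
Conditions: BnBr (2.5 equiv), K2CO3, DMF, 60 °C
Reagents that add atoms: benzyl bromide, BrCc1ccccc1
Why: Williamson ether synthesis on both phenols of the catechol should proceed cleanly, the aldehyde being inert to carbonate, and benzyl is chosen because it survives every later step and leaves by hydrogenolysis without touching the aryl methyl ether.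

Step 2
Reactants: 2 3,4-bis(benzyloxy)-5-methoxybenzaldehyde; 3 Meldrum's acid (2,2-dimethyl-1,3-dioxane-4,6-dione)
Product: 6 3-[3,4-bis(benzyloxy)-5-methoxyphenyl]propanoic acid, via arylidene Meldrum's acid 4 (not isolated), via benzyl Meldrum's acid 5 (not isolated)
Conditions: HCO2H/Et3N (5:2, TEAF), 95–100 °C; then aq. HCl
Reagents that add atoms: none
Why: A tandem Knoevenagel condensation, conjugate transfer reduction of the highly electrophilic alkylidene Meldrum's acid by formate, and hydrolysis–decarboxylation (the water of condensation opens the dioxanedione) should give the saturated acid in one pot without any metal catalyst that could cleave the benzyl ethers.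

Step 3
Reactants: 6 3-[3,4-bis(benzyloxy)-5-methoxyphenyl]propanoic acid; 7 (S)-4-isopropyloxazolidin-2-one
Product: 9 (S)-3-{3-[3,4-bis(benzyloxy)-5-methoxyphenyl]propanoyl}-4-isopropyloxazolidin-2-one, via mixed pivalic anhydride 8 (not isolated)
Conditions: PivCl, Et3N, THF, −20 °C; then LiCl, 7, −20 °C → rt
Reagents that add atoms: none
Why: Mixed-anhydride N-acylation of the oxazolidinone (LiCl/Et3N activation) attacks the less hindered acyl carbon of the pivalic anhydride and installs the Evans auxiliary without strong base.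

Step 4
Reactants: 9 (S)-3-{3-[3,4-bis(benzyloxy)-5-methoxyphenyl]propanoyl}-4-isopropyloxazolidin-2-one (two molecules)
Product: 12 (4S,4'S)-3,3'-{(2R,3R)-2,3-bis[(3,4-bis(benzyloxy)-5-methoxyphenyl)methyl]butanedioyl}bis(4-isopropyloxazolidin-2-one), via lithium Z-enolate 10 (not isolated), via trichlorotitanium Z-enolate 11 (not isolated)
Conditions: LDA (1.05 equiv), THF, −78 °C; then TiCl4 (1.05 equiv), −78 °C → rt; aq. NH4Cl
Reagents that add atoms: none
Why: LDA forms the chelated Z(O)-lithium enolate 10, TiCl4 converts it into the Ti(IV) enolate 11, and inner-sphere one-electron oxidation of the enolate by Ti(IV) (which leaves as Ti(III)) gives metal-bound α-acyl radicals that combine at their α-carbons to form the central C–C bond. The closest known reaction type is the oxidative homodimerisation of metal enolates of chiral N-acyl oxazolidinones (Ti(IV), Cu(II), iodine or hypervalent-iodine oxidants). No ring is closed. Each of the two new stereocentres is controlled by the C4 isopropyl group of the oxazolidinone on its own half: in the chelated Z-enolate it shields one face of the α-carbon, so the new bond forms anti to isopropyl, which for the (S)-auxiliary means R at that carbon (the same sense as Evans alkylation). Because both halves carry the same auxiliary, the preferred outcome is the C2-symmetric (2R,3R) dimer and not the (2R,3S) isomer. The step needs C–C homocoupling in preference to α-chlorination, O–C coupling or reprotonation, which one equivalent of oxidant at low temperature and the carbon-centred reactivity of the imide-stabilised radical should secure; it also needs facial selectivity, which the rigid chelate provides, and the benzyl ethers should survive because TiCl4 is taken up by the enolate at −78 °C.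

Step 5
Reactants: 12 the (2R,3R)-bis-imide dimer
Product: 13 (2R,3R)-2,3-bis[(3,4-bis(benzyloxy)-5-methoxyphenyl)methyl]butane-1,4-diol
Conditions: LiBH4 (excess), MeOH (2–4 equiv), THF, 0 °C → rt
Reagents that add atoms: none
Why: Reductive cleavage of both N-acyl oxazolidinones by LiBH4 at the exocyclic carbonyl is a non-basic reaction that should not epimerise the α-centres, and any trans-lactone formed in passing by alkoxide attack on the second imide is reduced to the same diol, while auxiliary 7 is released for recovery.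

Step 6
Reactants: 13 the (2R,3R)-diol
Product: 14 (2R,3R)-2,3-bis[(3,4-bis(benzyloxy)-5-methoxyphenyl)methyl]butane-1,4-diyl dimethanesulfonate
Conditions: MsCl (2.5 equiv), Et3N, CH2Cl2, −10 → 0 °C
Reagents that add atoms: methanesulfonyl chloride, CS(=O)(=O)Cl
Why: Sulfonylation through the sulfene is fast at low temperature, so both primary hydroxyls should be mesylated before the mono-mesylate can cyclise to a tetrahydrofuran, as precedented for 2,3-dibenzylbutane-1,4-diols.

Step 7
Reactants: 14 the (2R,3R)-dimesylate
Product: 15 5,5'-[(2R,3R)-2,3-dimethylbutane-1,4-diyl]bis[1,2-bis(benzyloxy)-3-methoxybenzene] (tetra-O-benzyl sauriol A)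
Conditions: LiEt3BH (excess), THF, 0 °C → rt
Reagents that add atoms: none
Why: SN2 displacement of both primary mesylates by the strongly nucleophilic triethylborohydride turns each CH2OMs into CH3 without affecting the adjacent stereocentres or the aryl ethers, the standard sulfonate-reduction endgame for 2,3-dimethyl-1,4-diarylbutane lignans.

Step 8
Reactants: 15 tetra-O-benzyl sauriol A
Product: 16 sauriol A, 5,5'-[(2R,3R)-2,3-dimethylbutane-1,4-diyl]bis(3-methoxybenzene-1,2-diol)
Conditions: H2 (1 atm), 10% Pd/C, EtOAc/MeOH, rt; filtration and concentration under argon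
Reagents that add atoms: none
Why: Catalytic hydrogenolysis removes the four benzyl ethers under neutral, reducing conditions that suit the oxidation-prone catechols and leave the aryl methyl ethers and the saturated chain untouched.

**Compound list**

1 | 5-hydroxyvanillin (3,4-dihydroxy-5-methoxybenzaldehyde) | COc1cc(C=O)cc(O)c1O | starting material
2 | 3,4-bis(benzyloxy)-5-methoxybenzaldehyde | COc1cc(C=O)cc(OCc2ccccc2)c1OCc1ccccc1 | intermediate
3 | Meldrum's acid (2,2-dimethyl-1,3-dioxane-4,6-dione) | CC1(C)OC(=O)CC(=O)O1 | starting material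
4 | arylidene Meldrum's acid, 5-[(3,4-bis(benzyloxy)-5-methoxyphenyl)methylidene]-2,2-dimethyl-1,3-dioxane-4,6-dione | COc1cc(C=C2C(=O)OC(C)(C)OC2=O)cc(OCc2ccccc2)c1OCc1ccccc1 | intermediate (not isolated)
5 | benzyl Meldrum's acid, 5-[(3,4-bis(benzyloxy)-5-methoxyphenyl)methyl]-2,2-dimethyl-1,3-dioxane-4,6-dione | COc1cc(CC2C(=O)OC(C)(C)OC2=O)cc(OCc2ccccc2)c1OCc1ccccc1 | intermediate (not isolated)
6 | 3-[3,4-bis(benzyloxy)-5-methoxyphenyl]propanoic acid | COc1cc(CCC(=O)O)cc(OCc2ccccc2)c1OCc1ccccc1 | intermediate
7 | (S)-4-isopropyloxazolidin-2-one | CC(C)[C@H]1COC(=O)N1 | starting material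
8 | mixed pivalic anhydride of acid 6 | COc1cc(CCC(=O)OC(=O)C(C)(C)C)cc(OCc2ccccc2)c1OCc1ccccc1 | intermediate (not isolated)
9 | (S)-3-{3-[3,4-bis(benzyloxy)-5-methoxyphenyl]propanoyl}-4-isopropyloxazolidin-2-one | COc1cc(CCC(=O)N2[C@@H](C(C)C)COC2=O)cc(OCc2ccccc2)c1OCc1ccccc1 | intermediate
10 | lithium Z-enolate of 9 | COc1cc(C/C=C(\O[Li])N2[C@@H](C(C)C)COC2=O)cc(OCc2ccccc2)c1OCc1ccccc1 | intermediate (not isolated)
11 | trichlorotitanium(IV) Z-enolate of 9 | COc1cc(C/C=C(\O[Ti](Cl)(Cl)Cl)N2[C@@H](C(C)C)COC2=O)cc(OCc2ccccc2)c1OCc1ccccc1 | intermediate (not isolated)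
12 | (4S,4'S)-3,3'-{(2R,3R)-2,3-bis[(3,4-bis(benzyloxy)-5-methoxyphenyl)methyl]butanedioyl}bis(4-isopropyloxazolidin-2-one) | COc1cc(C[C@@H](C(=O)N2[C@@H](C(C)C)COC2=O)[C@H](C(=O)N2[C@@H](C(C)C)COC2=O)Cc2cc(OC)c(OCc3ccccc3)c(OCc3ccccc3)c2)cc(OCc2ccccc2)c1OCc1ccccc1 | intermediate
13 | (2R,3R)-2,3-bis[(3,4-bis(benzyloxy)-5-methoxyphenyl)methyl]butane-1,4-diol | COc1cc(C[C@@H](CO)[C@H](CO)Cc2cc(OC)c(OCc3ccccc3)c(OCc3ccccc3)c2)cc(OCc2ccccc2)c1OCc1ccccc1 | intermediate
14 | (2R,3R)-2,3-bis[(3,4-bis(benzyloxy)-5-methoxyphenyl)methyl]butane-1,4-diyl dimethanesulfonate | COc1cc(C[C@@H](COS(C)(=O)=O)[C@H](COS(C)(=O)=O)Cc2cc(OC)c(OCc3ccccc3)c(OCc3ccccc3)c2)cc(OCc2ccccc2)c1OCc1ccccc1 | intermediate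
15 | 5,5'-[(2R,3R)-2,3-dimethylbutane-1,4-diyl]bis[1,2-bis(benzyloxy)-3-methoxybenzene] | COc1cc(C[C@@H](C)[C@H](C)Cc2cc(OC)c(OCc3ccccc3)c(OCc3ccccc3)c2)cc(OCc2ccccc2)c1OCc1ccccc1 | intermediate
16 | sauriol A, 5,5'-[(2R,3R)-2,3-dimethylbutane-1,4-diyl]bis(3-methoxybenzene-1,2-diol) | COc1cc(C[C@@H](C)[C@H](C)Cc2cc(O)c(O)c(OC)c2)cc(O)c1O | target

**Step count and risks**

Total step count: 8. Longest linear sequence: 8 steps (1 → 16).

Steps most likely to fail:

1. Step 4. The facial bias of the auxiliary may be too weak in a radical-type coupling, so that the (2R,3S) dimer forms alongside the wanted one; the enolate may also simply be reprotonated or chlorinated instead of coupling. The fallback sets out from 9 (and, for its second aryl unit, from 2) and comes back at 13, building the central bond in two polar alkylations instead of one oxidative coupling. Evans alkylation of 9 (NaHMDS, THF, −78 °C; tert-butyl bromoacetate) should give tert-butyl (3R)-3-[(3,4-bis(benzyloxy)-5-methoxyphenyl)methyl]-4-[(4S)-4-isopropyl-2-oxooxazolidin-3-yl]-4-oxobutanoate F1. Chemoselective LiBH4 reduction of the imide should give tert-butyl (3R)-3-[(3,4-bis(benzyloxy)-5-methoxyphenyl)methyl]-4-hydroxybutanoate F2. Acid-catalysed lactonisation (TsOH, toluene, 80 °C) should give (4R)-4-[(3,4-bis(benzyloxy)-5-methoxyphenyl)methyl]dihydrofuran-2(3H)-one F3. In parallel, NaBH4 reduction of 2 gives [3,4-bis(benzyloxy)-5-methoxyphenyl]methanol F4, and PBr3 converts it into 1,2-bis(benzyloxy)-5-(bromomethyl)-3-methoxybenzene F5. Alkylation of the lithium enolate of F3 (LiHMDS, THF, −78 °C) with F5, anti to the C4 substituent, should give the trans lactone (3R,4R)-3,4-bis[(3,4-bis(benzyloxy)-5-methoxyphenyl)methyl]dihydrofuran-2(3H)-one F6, and LiAlH4 reduction of F6 gives diol 13.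

2. Step 7. Hydride may attack sulfur instead of carbon at the β-branched primary centres, regenerating an alkoxide that closes onto the neighbouring mesylate to form a 3,4-disubstituted tetrahydrofuran. The fallback sets out from 14 and comes back at 15, replacing the polar hydride displacement with a radical dehalogenation. Finkelstein exchange (NaI, 2-butanone, reflux) should give the diiodide 5,5'-[(2R,3R)-2,3-bis(iodomethyl)butane-1,4-diyl]bis[1,2-bis(benzyloxy)-3-methoxybenzene] F7, and Bu3SnH with catalytic AIBN in toluene at 80 °C should reduce both C–I bonds to give 15.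

3. Step 5. Hydride may add to the endocyclic carbamate carbonyl of the two hindered, α-branched imides, opening the auxiliary ring to hydroxy-amides instead of releasing the diol. The fallback sets out from 12 and comes back at 13, separating auxiliary removal from reduction. Hydroperoxide hydrolysis (LiOH, H2O2, THF/H2O, 0 °C), which is selective for the exocyclic carbonyl, should give (2R,3R)-2,3-bis[(3,4-bis(benzyloxy)-5-methoxyphenyl)methyl]butanedioic acid F8, and BH3·THF reduction of both carboxylic acids gives 13.

**Further compounds**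

F1 | step 4 | tert-butyl (3R)-3-[(3,4-bis(benzyloxy)-5-methoxyphenyl)methyl]-4-[(4S)-4-isopropyl-2-oxooxazolidin-3-yl]-4-oxobutanoate | COc1cc(C[C@H](CC(=O)OC(C)(C)C)C(=O)N2[C@@H](C(C)C)COC2=O)cc(OCc2ccccc2)c1OCc1ccccc1
F2 | step 4 | tert-butyl (3R)-3-[(3,4-bis(benzyloxy)-5-methoxyphenyl)methyl]-4-hydroxybutanoate | COc1cc(C[C@H](CC(=O)OC(C)(C)C)CO)cc(OCc2ccccc2)c1OCc1ccccc1
F3 | step 4 | (4R)-4-[(3,4-bis(benzyloxy)-5-methoxyphenyl)methyl]dihydrofuran-2(3H)-one | COc1cc(C[C@@H]2CC(=O)OC2)cc(OCc2ccccc2)c1OCc1ccccc1
F4 | step 4 | [3,4-bis(benzyloxy)-5-methoxyphenyl]methanol | COc1cc(CO)cc(OCc2ccccc2)c1OCc1ccccc1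
F5 | step 4 | 1,2-bis(benzyloxy)-5-(bromomethyl)-3-methoxybenzene | COc1cc(CBr)cc(OCc2ccccc2)c1OCc1ccccc1
F6 | step 4 | (3R,4R)-3,4-bis[(3,4-bis(benzyloxy)-5-methoxyphenyl)methyl]dihydrofuran-2(3H)-one | COc1cc(C[C@H]2C(=O)OC[C@@H]2Cc2cc(OC)c(OCc3ccccc3)c(OCc3ccccc3)c2)cc(OCc2ccccc2)c1OCc1ccccc1
F7 | step 7 | 5,5'-[(2R,3R)-2,3-bis(iodomethyl)butane-1,4-diyl]bis[1,2-bis(benzyloxy)-3-methoxybenzene] | COc1cc(C[C@@H](CI)[C@H](CI)Cc2cc(OC)c(OCc3ccccc3)c(OCc3ccccc3)c2)cc(OCc2ccccc2)c1OCc1ccccc1
F8 | step 5 | (2R,3R)-2,3-bis[(3,4-bis(benzyloxy)-5-methoxyphenyl)methyl]butanedioic acid | COc1cc(C[C@@H](C(=O)O)[C@H](C(=O)O)Cc2cc(OC)c(OCc3ccccc3)c(OCc3ccccc3)c2)cc(OCc2ccccc2)c1OCc1ccccc1
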